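Labels: tetrahydrofuran ring O1–C2(aryl)–C3(C9H2OH)–C4(C7'H(OH)aryl)–C5H2. Retrosynthetic cuts, in order: the O–Si bonds, C7'–H, C7'–aryl, then O1–C2 and C4–C5 in one stroke, and last C3–C4.
Enabling feature: C2 bears an electron-rich aryl donor, C4 becomes an acceptor carbon once C7' is a carbonyl, and C3 links them, so C2–C3–C4 is a latent donor–acceptor cyclopropane ring. O1–C5 is one molecule of formaldehyde. The C3 and C4 arms are cis and can be tied as a γ-lactone ring (C7'(=O)–O–C9) fused to that cyclopropane.
Forward: cyclopropane ring from an enal and bromomalonate, lactone ring by reduction, tetrahydrofuran ring by strain-release (3+2) annulation with formaldehyde. Then the helper ester is lost, the lactone ring is opened to an amide, the second aryl is joined as an aryllithium, the ketone is reduced and the silyl groups are removed.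
Stereochemistry: C2 and C3 come from an (S)-diphenylprolinol silyl ether catalyst. C3 relays to C4 through ring fusions that can only be cis. C2 is re-formed in the key step under allylic 1,3-strain. C7' comes from an oxazaborolidine matched with the substrate bias.

Key step: step 4

Remark: ArT = 3-methoxy-4-(triisopropylsilyloxy)phenyl. Compound 1 is taken as the commercial E isomer, and paraformaldehyde as the commercial form of 7.

Step 1
Reactants: 1 (E)-coniferaldehyde, (E)-3-(4-hydroxy-3-methoxyphenyl)prop-2-enal
Product: 2 (E)-3-ArT-prop-2-enal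
Conditions: TIPSCl, imidazole, DMF, rt
Reagents that add atoms: triisopropylsilyl chloride, CC(C)[Si](Cl)(C(C)C)C(C)C
Why: Imidazole-promoted O-silylation of a phenol, with TIPS chosen over smaller silyl groups because it must outlast a Lewis acid and hot wet DMSO while leaving the para oxygen a strong donor.

Step 2
Reactants: 2 (E)-3-ArT-prop-2-enal; 3 dimethyl 2-bromomalonate
Product: 4 dimethyl (2S,3R)-2-ArT-3-formylcyclopropane-1,1-dicarboxylate (aryl and formyl trans)
Conditions: (S)-α,α-diphenylprolinol trimethylsilyl ether (20 mol %), 2,6-lutidine, CH2Cl2, 0 °C to rt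
Reagents that add atoms: none
Why: Iminium–enamine organocatalytic Michael-initiated ring closure, in which the malonate carbon adds to the Si face of the β-carbon (C2) left open by the diphenyl(silyloxy)methyl group and the enamine carbon C3 then displaces bromide (3-exo-tet), setting C2 (S) and C3 (R) with aryl and formyl trans.

Step 3
Reactants: 4 dimethyl (2S,3R)-2-ArT-3-formylcyclopropane-1,1-dicarboxylate
Product: 6 methyl (1S,5R,6S)-6-ArT-2-oxo-3-oxabicyclo[3.1.0]hexane-1-carboxylate (aryl exo: trans to C9 and to the lactone carbonyl, cis to the ester), via hydroxymethyl cyclopropane diester 5 (not isolated)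
Conditions: NaBH4, MeOH, 0 °C; then PPTS (cat.), toluene, 50 °C
Reagents that add atoms: none
Why: Chemoselective borohydride reduction of the aldehyde followed by lactonisation onto the one ester that is cis to the new CH2OH, so that C3 fixes the configuration of the now stereogenic C4 and the aryl group stays exo.

Step 4
Reactants: 6 methyl (1S,5R,6S)-6-ArT-2-oxo-3-oxabicyclo[3.1.0]hexane-1-carboxylate; 7 formaldehyde (charged as paraformaldehyde)
Product: 8 methyl (1R,5R,6S)-6-ArT-2-oxo-3,7-dioxabicyclo[3.3.0]octane-1-carboxylate (cis-fused tetrahydrofuran–lactone, angular ester on C4, aryl on the convex face and trans to C9)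
Conditions: Sn(OTf)2 (10 mol %), (CH2O)n (5 equiv), 4 Å MS, CH2Cl2, 0 °C to rt
Reagents that add atoms: none
Why: Sn(OTf)2 chelates the lactone and ester carbonyls on C4, the C2–C4 bond (the only ring bond flanked by the aryl donor and both acceptors) ionises to a para-silyloxybenzyl cation at C2 and a tin enolate at C4, and monomeric formaldehyde set free from the polymer is taken up between the two termini, its electrophilic carbon by C4 (C4–C5) and its oxygen by C2 (O1–C2). The closest known reaction type is the Lewis acid catalysed (3+2) annulation of 2-arylcyclopropane-1,1-dicarboxylates with aldehydes to tetrahydrofuran-3,3-dicarboxylates, of which the unsubstituted aldehyde and the lactone-tied diester are new members. The single ring closed is the tetrahydrofuran, by 5-exo-trig attack of the tin alkoxide O1 on the quinone-methide-like C2 when C4–C5 forms first, or by 5-(enolexo)-endo-trig attack of C4 on the oxocarbenium carbon C5 when O1–C2 forms first, the bonds made being the same. C3 is untouched and controls C4, because the O1–C5 bridge anchored at C2 can reach only the lactone face that C2 already occupies, so that C5 takes the place of C2 on C4 and only the cis-fused bicycle can form. C2 is planar in the open form, and the rotamer into which the exo-aryl cyclopropane opens holds C3–H in the plane of the aryl cation (minimal allylic 1,3-strain), so that O1 arriving from the C4 side leaves the aryl group trans to C9 on the convex face, a net retention. The step therefore needs this ionised, retentive course to outrun the invertive rear-side capture known for weaker donors, which is secured by the strongly donating 4-silyloxy-3-methoxyphenyl group, by the poor oxygen nucleophilicity and high carbon electrophilicity of formaldehyde, and by the bulky TIPS group that keeps triflate off silicon.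

Step 5
Reactants: 8 methyl (1R,5R,6S)-6-ArT-2-oxo-3,7-dioxabicyclo[3.3.0]octane-1-carboxylate
Product: 9 (1R,5R,6S)-6-ArT-3,7-dioxabicyclo[3.3.0]octan-2-one
Conditions: LiCl, H2O (2 equiv), DMSO, 130 °C
Reagents that add atoms: none
Why: Krapcho dealkoxycarbonylation, in which chloride takes the methyl group of the doubly activated ester, carbon dioxide leaves and the lactone enolate is protonated, and since only the cis-fused bicycle is attainable the proton lands on the convex face and C4 emerges R with its carbonyl arm still cis to C9.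

Step 6
Reactants: 9 (1R,5R,6S)-6-ArT-3,7-dioxabicyclo[3.3.0]octan-2-one
Product: 10 (3R,4R,5S)-5-ArT-4-(hydroxymethyl)-N-methoxy-N-methyltetrahydrofuran-3-carboxamide
Conditions: MeNH(OMe)·HCl, i-PrMgCl, THF, −20 to 0 °C; aq. NH4Cl
Reagents that add atoms: N,O-dimethylhydroxylamine hydrochloride, CNOC.Cl
Why: Aminolysis of a γ-lactone by the chloromagnesium amide of N,O-dimethylhydroxylamine (Weinreb amide formation) frees C9–OH without touching C2, C3 or C4, the low temperature keeping C4–H in place.

Step 7
Reactants: 10 (3R,4R,5S)-5-ArT-4-(hydroxymethyl)-N-methoxy-N-methyltetrahydrofuran-3-carboxamide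
Product: 11 (3R,4R,5S)-5-ArT-4-[(tert-butyldimethylsilyloxy)methyl]-N-methoxy-N-methyltetrahydrofuran-3-carboxamide
Conditions: TBSCl, imidazole, CH2Cl2, 0 °C to rt
Reagents that add atoms: tert-butyldimethylsilyl chloride, CC(C)(C)[Si](C)(C)Cl
Why: Imidazole-promoted silylation of the primary alcohol, run at once, blocks relactonisation and installs a third fluoride-labile group so that a single reagent can finish the synthesis.

Step 8
Reactants: 12 4-bromo-2-methoxyphenol
Product: 13 (4-bromo-2-methoxyphenoxy)triisopropylsilane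
Conditions: TIPSCl, imidazole, DMF, rt
Reagents that add atoms: triisopropylsilyl chloride, CC(C)[Si](Cl)(C(C)C)C(C)C
Why: Standard phenol silylation that masks the acidic OH before halogen–lithium exchange.

Step 9
Reactants: 11 (3R,4R,5S)-5-ArT-4-[(tert-butyldimethylsilyloxy)methyl]-N-methoxy-N-methyltetrahydrofuran-3-carboxamide; 13 (4-bromo-2-methoxyphenoxy)triisopropylsilane
Product: 16 ArT {(3R,4R,5S)-5-ArT-4-[(tert-butyldimethylsilyloxy)methyl]tetrahydrofuran-3-yl} ketone, via aryllithium 14 (not isolated), via tetrahedral lithium adduct 15 (not isolated)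
Conditions: 13, n-BuLi, THF, −78 °C; then 11, −78 °C; aq. NH4Cl
Reagents that add atoms: none
Why: Bromine–lithium exchange and Weinreb ketone synthesis, in which the chelated tetrahedral adduct survives until the quench, so that one aryl group only is delivered and the C4–H next to the new ketone meets nothing more basic than buffered water.

Step 10
Reactants: 16 ArT {(3R,4R,5S)-5-ArT-4-[(tert-butyldimethylsilyloxy)methyl]tetrahydrofuran-3-yl} ketone
Product: 17 (S)-ArT{(3R,4R,5S)-5-ArT-4-[(tert-butyldimethylsilyloxy)methyl]tetrahydrofuran-3-yl}methanol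
Conditions: Me-CBS (1-methyl-3,3-diphenyltetrahydro-1H,3H-pyrrolo[1,2-c][1,3,2]oxazaborole, 0.3 equiv, the one enantiomer that gives 17), BH3·SMe2, THF, −30 °C; then MeOH
Reagents that add atoms: none
Why: Corey–Bakshi–Shibata reduction, in which the oxazaborolidine of the appropriate hand, with the aryl group as the large flank, delivers hydride to the face giving the 7'S alcohol, the same face favoured by acyclic 1,2-induction from C4 (C3 as largest α-substituent anti to the hydride, C4–H next to the aryl), so that catalyst and substrate are matched.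

Step 11
Reactants: 17 (S)-ArT{(3R,4R,5S)-5-ArT-4-[(tert-butyldimethylsilyloxy)methyl]tetrahydrofuran-3-yl}methanol
Product: 18 (2S,3R,4R)-2-(4-hydroxy-3-methoxyphenyl)-4-[(S)-hydroxy(4-hydroxy-3-methoxyphenyl)methyl]-3-(hydroxymethyl)tetrahydrofuran
Conditions: Bu4NF, AcOH, THF, 0 °C to rt
Reagents that add atoms: none
Why: Fluoride-induced cleavage of all three silyl ethers, buffered with acetic acid so that free phenoxides able to expel the benzylic oxygen functions as quinone methides do not build up, leaves the four stereocentres untouched.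

Compound list
1 | (E)-coniferaldehyde | COc1cc(/C=C/C=O)ccc1O | starting material
2 | (E)-3-[3-methoxy-4-(triisopropylsilyloxy)phenyl]prop-2-enal | COc1cc(/C=C/C=O)ccc1O[Si](C(C)C)(C(C)C)C(C)C | intermediate
3 | dimethyl 2-bromomalonate | COC(=O)C(Br)C(=O)OC | starting material
4 | dimethyl (2S,3R)-2-ArT-3-formylcyclopropane-1,1-dicarboxylate | O=C[C@@H]1[C@@H](c2ccc(O[Si](C(C)C)(C(C)C)C(C)C)c(OC)c2)C1(C(=O)OC)C(=O)OC | intermediate
5 | dimethyl (2S,3R)-2-ArT-3-(hydroxymethyl)cyclopropane-1,1-dicarboxylate | OC[C@@H]1[C@@H](c2ccc(O[Si](C(C)C)(C(C)C)C(C)C)c(OC)c2)C1(C(=O)OC)C(=O)OC | intermediate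
6 | methyl (1S,5R,6S)-6-ArT-2-oxo-3-oxabicyclo[3.1.0]hexane-1-carboxylate, aryl exo | O=C1OC[C@@H]2[C@@H](c3ccc(O[Si](C(C)C)(C(C)C)C(C)C)c(OC)c3)[C@]12C(=O)OC | intermediate
7 | formaldehyde (as paraformaldehyde) | C=O | starting material
8 | methyl (1R,5R,6S)-6-ArT-2-oxo-3,7-dioxabicyclo[3.3.0]octane-1-carboxylate | O=C1OC[C@@H]2[C@@H](c3ccc(O[Si](C(C)C)(C(C)C)C(C)C)c(OC)c3)OC[C@]12C(=O)OC | intermediate
9 | (1R,5R,6S)-6-ArT-3,7-dioxabicyclo[3.3.0]octan-2-one | O=C1OC[C@@H]2[C@@H](c3ccc(O[Si](C(C)C)(C(C)C)C(C)C)c(OC)c3)OC[C@H]12 | intermediate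
10 | (3R,4R,5S)-5-ArT-4-(hydroxymethyl)-N-methoxy-N-methyltetrahydrofuran-3-carboxamide | CON(C)C(=O)[C@H]1CO[C@H](c2ccc(O[Si](C(C)C)(C(C)C)C(C)C)c(OC)c2)[C@H]1CO | intermediate
11 | (3R,4R,5S)-5-ArT-4-[(tert-butyldimethylsilyloxy)methyl]-N-methoxy-N-methyltetrahydrofuran-3-carboxamide | CON(C)C(=O)[C@H]1CO[C@H](c2ccc(O[Si](C(C)C)(C(C)C)C(C)C)c(OC)c2)[C@H]1CO[Si](C)(C)C(C)(C)C | intermediate
12 | 4-bromo-2-methoxyphenol | COc1cc(Br)ccc1O | starting material
13 | (4-bromo-2-methoxyphenoxy)triisopropylsilane | COc1cc(Br)ccc1O[Si](C(C)C)(C(C)C)C(C)C | intermediate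
14 | [3-methoxy-4-(triisopropylsilyloxy)phenyl]lithium | [Li]c1ccc(O[Si](C(C)C)(C(C)C)C(C)C)c(OC)c1 | intermediate
15 | lithium alkoxide of the aryl N-methoxy-N-methyl hemiaminal from 11 and 14 (C7' undefined) | [Li+].[O-]C(N(C)OC)(c1ccc(O[Si](C(C)C)(C(C)C)C(C)C)c(OC)c1)[C@H]2CO[C@H](c3ccc(O[Si](C(C)C)(C(C)C)C(C)C)c(OC)c3)[C@H]2CO[Si](C)(C)C(C)(C)C | intermediate
16 | ArT {(3R,4R,5S)-5-ArT-4-[(tert-butyldimethylsilyloxy)methyl]tetrahydrofuran-3-yl} ketone | COc1cc(C(=O)[C@H]2CO[C@H](c3ccc(O[Si](C(C)C)(C(C)C)C(C)C)c(OC)c3)[C@H]2CO[Si](C)(C)C(C)(C)C)ccc1O[Si](C(C)C)(C(C)C)C(C)C | intermediate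
17 | (S)-ArT{(3R,4R,5S)-5-ArT-4-[(tert-butyldimethylsilyloxy)methyl]tetrahydrofuran-3-yl}methanol | COc1cc([C@@H](O)[C@H]2CO[C@H](c3ccc(O[Si](C(C)C)(C(C)C)C(C)C)c(OC)c3)[C@H]2CO[Si](C)(C)C(C)(C)C)ccc1O[Si](C(C)C)(C(C)C)C(C)C | intermediate
18 | (2S,3R,4R)-2-(4-hydroxy-3-methoxyphenyl)-4-[(S)-hydroxy(4-hydroxy-3-methoxyphenyl)methyl]-3-(hydroxymethyl)tetrahydrofuran | COc1cc([C@@H](O)[C@H]2CO[C@H](c3ccc(O)c(OC)c3)[C@H]2CO)ccc1O | target

Total step count: 11. Longest linear sequence: 10 steps (steps 1–7 and 9–11, from 1).

Steps most likely to fail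

Step 4. The opened cyclopropane may be captured from the rear of the breaking C2–C4 bond. That would invert C2 and turn the aryl group into the concave face. Formaldehyde may also be taken up too slowly, so that the zwitterion recloses, is hydrated by water carried in with the polymer, or alkylates another arene.

The fallback makes the same two bonds one at a time with known reactions, the C–O bond last. It sets out from 4 and comes back at 8.
- Borohydride reduction of 4 at −40 °C (via 5) and immediate silylation (TBSCl, imidazole) should give dimethyl (2S,3R)-2-ArT-3-[(tert-butyldimethylsilyloxy)methyl]cyclopropane-1,1-dicarboxylate F1.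
- Hydrogenolysis (H2, Pd/C, EtOAc) cleaves the benzylic donor–acceptor bond C2–C4 to dimethyl 2-[(2R)-1-ArT-3-(tert-butyldimethylsilyloxy)propan-2-yl]malonate F2.
- Base-catalysed hydroxymethylation (paraformaldehyde, cat. DBU, THF) makes C4–C5 in dimethyl 2-(hydroxymethyl)-2-[(2R)-1-ArT-3-(tert-butyldimethylsilyloxy)propan-2-yl]malonate F3, in which C4 is not yet stereogenic.
- DDQ (CH2Cl2, 0 °C) oxidises the benzylic C2–H to the cation. The C5 hydroxyl traps it 5-exo under allylic 1,3-strain control, giving the 2,3-trans diester dimethyl (4R,5S)-5-ArT-4-[(tert-butyldimethylsilyloxy)methyl]dihydrofuran-3,3(2H)-dicarboxylate F4.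
- HF·pyridine (THF, 0 °C) removes the alkyl silyl ether, and dimethyl (4R,5S)-5-ArT-4-(hydroxymethyl)dihydrofuran-3,3(2H)-dicarboxylate F5 lactonises onto the cis ester, which is 8.

Step 5. The aryl silyl ether may be lost in hot wet DMSO. The transient C4 enolate may also expel O1 by β-elimination, which would open the tetrahedrofuran ring just made. The fallback replaces halide dealkylation in a polar medium by hydrolysis and thermal decarboxylation of the isolated acid in a non-polar one. It sets out from 8 and comes back at 9. Me3SnOH (1,2-dichloroethane, 80 °C, KHSO4 work-up, which recloses any opened lactone) should give (1R,5R,6S)-6-ArT-2-oxo-3,7-dioxabicyclo[3.3.0]octane-1-carboxylic acid F6. In refluxing toluene this acid loses carbon dioxide through the cyclic enol pathway and tautomerises to the cis-fused 9.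

Step 10. The oxazaborolidine may fail to tell the aryl flank from the branched ring flank, and a slow catalysed path may let free borane reduce the ketone, both eroding facial selectivity at C7'. The fallback gives up catalyst control and relies on the substrate alone. It sets out from 16 and comes back at 17. The bulky hydride LiBH(s-Bu)3 (THF, −78 °C) attacks anti to C3 along the path next to C4–H, the 1,2-induction that leads to the 7'S alcohol. No new compound is made on the way.

Further compounds
F1 | step 4 | dimethyl (2S,3R)-2-ArT-3-[(tert-butyldimethylsilyloxy)methyl]cyclopropane-1,1-dicarboxylate | CC(C)(C)[Si](C)(C)OC[C@@H]1[C@@H](c2ccc(O[Si](C(C)C)(C(C)C)C(C)C)c(OC)c2)C1(C(=O)OC)C(=O)OC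
F2 | step 4 | dimethyl 2-[(2R)-1-ArT-3-(tert-butyldimethylsilyloxy)propan-2-yl]malonate | COC(=O)C(C(=O)OC)[C@@H](Cc1ccc(O[Si](C(C)C)(C(C)C)C(C)C)c(OC)c1)CO[Si](C)(C)C(C)(C)C
F3 | step 4 | dimethyl 2-(hydroxymethyl)-2-[(2R)-1-ArT-3-(tert-butyldimethylsilyloxy)propan-2-yl]malonate | COC(=O)C(CO)(C(=O)OC)[C@@H](Cc1ccc(O[Si](C(C)C)(C(C)C)C(C)C)c(OC)c1)CO[Si](C)(C)C(C)(C)C
F4 | step 4 | dimethyl (4R,5S)-5-ArT-4-[(tert-butyldimethylsilyloxy)methyl]dihydrofuran-3,3(2H)-dicarboxylate | COC(=O)C1(C(=O)OC)CO[C@H](c2ccc(O[Si](C(C)C)(C(C)C)C(C)C)c(OC)c2)[C@H]1CO[Si](C)(C)C(C)(C)C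
F5 | step 4 | dimethyl (4R,5S)-5-ArT-4-(hydroxymethyl)dihydrofuran-3,3(2H)-dicarboxylate | COC(=O)C1(C(=O)OC)CO[C@H](c2ccc(O[Si](C(C)C)(C(C)C)C(C)C)c(OC)c2)[C@H]1CO
F6 | step 5 | (1R,5R,6S)-6-ArT-2-oxo-3,7-dioxabicyclo[3.3.0]octane-1-carboxylic acid | O=C1OC[C@@H]2[C@@H](c3ccc(O[Si](C(C)C)(C(C)C)C(C)C)c(OC)c3)OC[C@]12C(=O)O
F0 | step 10 | none | none
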